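I ask first how much starting material is left over at the end, counting everything in fractions of the starting material charged.

    intermediate B ⇌ intermediate C (K1 = 0.64, k1 = 0.0042 min⁻¹)
    starting material + protic impurity → quenched substrate (k2 = 0.0019 M⁻¹ min⁻¹)
    starting material → target (k3 = 0.0016 min⁻¹)
    intermediate A ⇌ intermediate B (K4 = 8.6, k4 = 0.0059 min⁻¹)
    intermediate A → side product (k5 = 9.9 × 10⁻⁴ min⁻¹)
    starting material → intermediate A (k6 = 0.0023 min⁻¹)

| flask | starting material | protic impurity | time |
|---|---|---|---|
| autumn | 0.50 M | 0.0200 M | 3.0 d |
| dawn | 0.50 M | 0.0400 M | 3.0 d |
| dusk | 0.50 M | 0.0800 M | 3.0 d |
| spring | 0.50 M | 0.150 M | 3.0 d |
| midnight | 0.50 M | 0.300 M | 3.0 d |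

* amount of target at the end, in percent of the starting material charged for autumn, dawn, dusk, spring, midnight, in this order
* the course of these numbers from the first flask to the last (hardly changes / rises, then falls / falls, then rises / falls all the way / rises all the way)

- "hardly changes" means that all values lie within two and a half points (for a concentration: within two and a half percent of the largest)
- run time (autumn): 3.0 d

1. The leftover. The steps to target and to intermediate A together consume starting material at 0.00390 min⁻¹. Over 3.0 d that makes 16.8 lifetimes, so the reckoned leftover is <0.001% of the charge even before the quench is counted.

2. The clean end. No step leads from intermediate A back to starting material or on to target, so target is one branch of a partition. With no impurity, its share is the step to target over both steps, 41.0%.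

3. The flat end. Let p be the impurity charge as a fraction of the starting material charged: 0.0400 in autumn, 0.600 in midnight. I call exposure the quench constant times the starting material charge, over the two first-order steps together: 0.244. With the impurity held flat, the quench is pseudo-first-order, and target becomes the clean share divided by one plus exposure times p. That gives 35.8% for midnight.

4. The weak link. The quench consumes impurity as well as starting material, so p does not stay flat. Its remaining fraction is e to the minus exposure/(1 + exposure × p), which is 80.9% of its own charge in midnight.

5. The join. I replace p by the mean of its start and end values. Midnight then gives 36.2% and autumn 40.7%. Target falls as p grows, and the gap of 4.5 percentage points is wider than the margin for "hardly changes". I commit to a fall all the way.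

The forecast gives 40.7%, 40.3%, 39.65%, 38.5% and 36.3%, and calls the course "falls all the way". It starts from “Target comes only from starting material”. For the midnight flask it gives 36.3% where I reckon 36.2%.

The flasks give 40.7%, 40.3%, 39.6%, 38.5% and 36.3%, and the course is "falls all the way".

In autumn at 0.123 d, starting material goes to intermediate A 1.4 times as fast as to target. Quenched substrate ends in autumn at 0.858%, against 11.6% in midnight, and target in midnight stands 4.4 points lower than in autumn. With the exposure of 0.244, midnight was reckoned to keep 80.9% of its impurity, and it keeps 81%. Dusk, at p of 0.160, reckons to 39.6%, and its target reading is 39.6%.

The numbers belong to no real substance; the run is a simulation.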